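**Retrosynthetic overview**
1. Structural feature used: in ring C, C2 is bonded to ring B (4'-OMe para to that bond) and is β to the C4 carbonyl, and C3 must carry oxygen. C2=C3 is therefore traced back to an alkyne C2≡C3 that accepts O1 at C2 and a placeholder electrophile (I+) at C3.
2. Late stage: the O–S bond of the sulfate is made on the only free hydroxyl of 5,3'-di-O-benzylombuin. That C3–OH comes from C3–I by way of C3–B, and the two benzyl ethers that remain are removed afterwards by hydrogenolysis.
3. Key disconnection: O1–C2 of ring C, back to a diaryl ynone whose ring A has two symmetry-equivalent ortho benzyloxy groups. One becomes O1 and loses its benzyl; the other stays as the masked 5-OH.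
4. Ynone: the C3–C4 bond comes from the ring-B acetylide (from isovanillin) and the ring-A aldehyde (from 2,4,6-trihydroxybenzaldehyde), followed by oxidation.
5. Ring order: rings A and B are purchased, and ring C is the only ring formed.

Key step: step 7

Remark: the target has no stereogenic element, so no enantiocontrol is needed; the one carbinol centre that appears on the way is racemic and is erased by oxidation.
Assumption: the target is drawn as the free hydrogen sulfate. Such acids catalyse their own hydrolysis, so the sulfate is carried as its triethylammonium salt and protonated only in the last step.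

**Route**

Step 1
Reactants: 1 2,4,6-trihydroxybenzaldehyde
Product: 2 2,6-dihydroxy-4-methoxybenzaldehyde
Conditions: MeI (1.05 equiv), NaHCO3 (1.2 equiv), DMF, 30 °C, closed flask
Reagents that add atoms: iodomethane, CI
Why: Williamson ether synthesis under acidity control, in which bicarbonate ionises only the 4-OH (the vinylogous acid para to the formyl group) while the 2- and 6-OH are held in hydrogen bonds to the formyl oxygen, so one equivalent of MeI should end up on O4.

Step 2
Reactants: 2 2,6-dihydroxy-4-methoxybenzaldehyde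
Product: 3 2,6-bis(benzyloxy)-4-methoxybenzaldehyde
Conditions: BnBr (2.5 equiv), K2CO3 (3 equiv), cat. Bu4NI, DMF, 65 °C
Reagents that add atoms: benzyl bromide, BrCc1ccccc1
Why: Williamson ether synthesis, in which carbonate in warm DMF breaks the chelates of the two equivalent ortho phenols and the non-enolisable aldehyde is inert to the conditions.

Step 3
Reactants: 4 isovanillin (3-hydroxy-4-methoxybenzaldehyde)
Product: 5 3-benzyloxy-4-methoxybenzaldehyde
Conditions: BnBr (1.1 equiv), K2CO3 (1.5 equiv), DMF, rt
Reagents that add atoms: benzyl bromide, BrCc1ccccc1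
Why: Williamson ether synthesis on the single phenol of isovanillin, with no competing nucleophilic site.

Step 4
Reactants: 5 3-benzyloxy-4-methoxybenzaldehyde
Product: 6 2-benzyloxy-4-ethynyl-1-methoxybenzene
Conditions: dimethyl (1-diazo-2-oxopropyl)phosphonate (1.3 equiv), K2CO3 (2 equiv), MeOH–THF, rt
Reagents that add atoms: Ohira–Bestmann reagent, CC(=O)C(=[N+]=[N-])P(=O)(OC)OC
Why: Ohira–Bestmann variant of the Seyferth–Gilbert homologation, in which methanolysis frees the diazomethylphosphonate anion, this adds to the aldehyde, and loss of phosphate and N2 followed by 1,2-hydrogen shift gives the terminal alkyne without touching the ethers.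

Step 5
Reactants: 6 2-benzyloxy-4-ethynyl-1-methoxybenzene; 3 2,6-bis(benzyloxy)-4-methoxybenzaldehyde
Product: 8 1-[2,6-bis(benzyloxy)-4-methoxyphenyl]-3-(3-benzyloxy-4-methoxyphenyl)prop-2-yn-1-ol (racemic), via lithium acetylide 7 (not isolated)
Conditions: 6 (1.1 equiv), nBuLi (1.05 equiv), THF, −78 °C; then 3, −78 → 0 °C; H2O quench
Reagents that add atoms: none
Why: 1,2-addition of a lithium acetylide to a non-enolisable aldehyde forms the C3–C4 bond, and the new carbinol centre is formed racemic, which is harmless because it becomes the C4 carbonyl in the next step.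

Step 6
Reactants: 8 1-[2,6-bis(benzyloxy)-4-methoxyphenyl]-3-(3-benzyloxy-4-methoxyphenyl)prop-2-yn-1-ol
Product: 9 1-[2,6-bis(benzyloxy)-4-methoxyphenyl]-3-(3-benzyloxy-4-methoxyphenyl)prop-2-yn-1-one
Conditions: activated MnO2 (15 equiv), CH2Cl2, rt
Reagents that add atoms: none
Why: MnO2 oxidation of an alcohol that is both benzylic and propargylic, run under neutral conditions so that the easily ionised, electron-rich carbinol does not rearrange (Meyer–Schuster type).

Step 7
Reactants: 9 1-[2,6-bis(benzyloxy)-4-methoxyphenyl]-3-(3-benzyloxy-4-methoxyphenyl)prop-2-yn-1-one; 10 iodine monochloride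
Product: 12 5-benzyloxy-2-(3-benzyloxy-4-methoxyphenyl)-3-iodo-7-methoxychromen-4-one, via O1-benzyl oxonium chloride 11 (not isolated)
Conditions: ICl (1.05 equiv, 1 M in CH2Cl2, slow addition), CH2Cl2, −78 °C; aq Na2S2O3
Reagents that add atoms: iodine monochloride (10), ClI
Why: ICl binds the C2≡C3 triple bond as an iodonium-type complex whose positive charge leans towards C2, a lone pair of one ortho benzyloxy oxygen adds to C2 anti to iodine to give oxonium ion 11, and chloride then removes the benzyl group at its CH2 carbon (SN2), which releases benzyl chloride and makes the closure irreversible. The closest known reaction type is the ICl-induced electrophilic cyclisation of 2-alkoxyaryl alkynyl ketones to 3-iodochromones with loss of the alkyl halide. Ring C closes in the 6-endo-dig mode through the O1–C2 bond, and no stereocentre is created. The first selectivity needed is 6-endo over 5-exo closure (aurone skeleton), and it is secured by the polarisation of the alkyne: C2 is the β-carbon of the ynone and is conjugated with the 4'-methoxy group of ring B, whereas cationic character at C3 next to the carbonyl is disfavoured. The second is alkyne activation over aromatic iodination at the two free C–H positions of the trialkoxy ring A, which is addressed by slow addition of one equivalent of ICl at −78 °C, by the acyl group on that ring and by the fast intramolecular trapping. No regiochemical question arises between the two ortho ethers because they are equivalent by symmetry, so the one that is not used remains as the protected 5-OH.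

Step 8
Reactants: 12 5-benzyloxy-2-(3-benzyloxy-4-methoxyphenyl)-3-iodo-7-methoxychromen-4-one
Product: 13 5-benzyloxy-2-(3-benzyloxy-4-methoxyphenyl)-7-methoxy-3-(4,4,5,5-tetramethyl-1,3,2-dioxaborolan-2-yl)chromen-4-one
Conditions: B2pin2 (1.5 equiv), PdCl2(dppf)·CH2Cl2 (5 mol %), KOAc (3 equiv), 1,4-dioxane, 80 °C; short silica plug
Reagents that add atoms: bis(pinacolato)diboron, CC1(C)OB(OC1(C)C)B1OC(C)(C)C(C)(C)O1
Why: Miyaura borylation, in which Pd(0) inserts into the weak C3–I bond (the elementary step that lets 3-iodochromones enter cross-couplings), acetate-assisted transmetalation with B2pin2 and reductive elimination give C3–B, and the weak base KOAc holds back Suzuki-type dimerisation and spares the pyranone.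

Step 9
Reactants: 13 5-benzyloxy-2-(3-benzyloxy-4-methoxyphenyl)-7-methoxy-3-(4,4,5,5-tetramethyl-1,3,2-dioxaborolan-2-yl)chromen-4-one
Product: 14 5-benzyloxy-2-(3-benzyloxy-4-methoxyphenyl)-3-hydroxy-7-methoxychromen-4-one (5,3'-di-O-benzylombuin)
Conditions: 30% aq H2O2 (3 equiv), NaHCO3, THF–H2O, 0 °C → rt
Reagents that add atoms: hydrogen peroxide, OO
Why: boronate oxidation, in which hydroperoxide adds to boron and C3 migrates from B to O (1,2-metallate shift), and the flavonol formed tolerates basic peroxide since flavonols are themselves made in that medium in the Algar–Flynn–Oyamada reaction.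

Step 10
Reactants: 14 5-benzyloxy-2-(3-benzyloxy-4-methoxyphenyl)-3-hydroxy-7-methoxychromen-4-one
Product: 15 triethylammonium 5-benzyloxy-2-(3-benzyloxy-4-methoxyphenyl)-7-methoxy-4-oxochromen-3-yl sulfate
Conditions: SO3·NMe3 (5 equiv), Et3N (10 equiv), DMF, 60 °C; silica, CH2Cl2–MeOH with 1% Et3N
Reagents that add atoms: sulfur trioxide–trimethylamine complex, C[N+](C)(C)S(=O)(=O)[O-]; triethylamine, CCN(CC)CC
Why: O-sulfation with an amine–SO3 complex, in which the 3-OH is the only free hydroxyl, Et3N raises its nucleophilicity by breaking the hydrogen bond to C4=O, and the volatile trimethylamine leaves so that the product is obtained as the organic-soluble triethylammonium salt.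

Step 11
Reactants: 15 triethylammonium 5-benzyloxy-2-(3-benzyloxy-4-methoxyphenyl)-7-methoxy-4-oxochromen-3-yl sulfate
Product: 16 triethylammonium 5-hydroxy-2-(3-hydroxy-4-methoxyphenyl)-7-methoxy-4-oxochromen-3-yl sulfate
Conditions: H2 (1 atm), 10% Pd/C, MeOH–THF, rt; Sephadex LH-20 (MeOH)
Reagents that add atoms: none
Why: catalytic hydrogenolysis of the two aryl benzyl ethers (5-O and 3'-O), under which the sulfate monoester anion, the methyl ethers and the C2=C3 bond of the conjugated pyranone are inert at atmospheric pressure.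

Step 12
Reactants: 16 triethylammonium 5-hydroxy-2-(3-hydroxy-4-methoxyphenyl)-7-methoxy-4-oxochromen-3-yl sulfate
Product: 17 ombuin 3-O-sulfate (5-hydroxy-2-(3-hydroxy-4-methoxyphenyl)-7-methoxy-4-oxochromen-3-yl hydrogen sulfate)
Conditions: Dowex 50WX8 (H+ form), MeOH–H2O, 0–5 °C; freeze-dry at once, store cold and dry
Reagents that add atoms: none
Why: cation exchange on a sulfonic acid resin swaps triethylammonium for a proton without adding a soluble acid, and low temperature with immediate lyophilisation limits acid-catalysed loss of the sulfate.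

**Compound list**
1 | 2,4,6-trihydroxybenzaldehyde | O=Cc1c(O)cc(O)cc1O | starting material
2 | 2,6-dihydroxy-4-methoxybenzaldehyde | COc1cc(O)c(C=O)c(O)c1 | intermediate
3 | 2,6-bis(benzyloxy)-4-methoxybenzaldehyde | COc1cc(OCc2ccccc2)c(C=O)c(OCc2ccccc2)c1 | intermediate
4 | isovanillin (3-hydroxy-4-methoxybenzaldehyde) | COc1ccc(C=O)cc1O | starting material
5 | 3-benzyloxy-4-methoxybenzaldehyde | COc1ccc(C=O)cc1OCc1ccccc1 | intermediate
6 | 2-benzyloxy-4-ethynyl-1-methoxybenzene | COc1ccc(C#C)cc1OCc1ccccc1 | intermediate
7 | lithium (3-benzyloxy-4-methoxyphenyl)acetylide (not isolated) | COc1ccc(C#C[Li])cc1OCc1ccccc1 | intermediate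
8 | 1-[2,6-bis(benzyloxy)-4-methoxyphenyl]-3-(3-benzyloxy-4-methoxyphenyl)prop-2-yn-1-ol (racemic) | COc1cc(OCc2ccccc2)c(C(O)C#Cc2ccc(OC)c(OCc3ccccc3)c2)c(OCc2ccccc2)c1 | intermediate
9 | 1-[2,6-bis(benzyloxy)-4-methoxyphenyl]-3-(3-benzyloxy-4-methoxyphenyl)prop-2-yn-1-one | COc1cc(OCc2ccccc2)c(C(=O)C#Cc2ccc(OC)c(OCc3ccccc3)c2)c(OCc2ccccc2)c1 | intermediate
10 | iodine monochloride | ClI | starting material
11 | 1-benzyl-5-benzyloxy-2-(3-benzyloxy-4-methoxyphenyl)-3-iodo-7-methoxy-4-oxo-4H-chromen-1-ium chloride (not isolated) | COC1=CC(OCc2ccccc2)=C2C(=O)C(I)=C(c3ccc(OC)c(OCc4ccccc4)c3)[O+](Cc3ccccc3)C2=C1.[Cl-] | intermediate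
12 | 5-benzyloxy-2-(3-benzyloxy-4-methoxyphenyl)-3-iodo-7-methoxychromen-4-one | COc1cc(OCc2ccccc2)c2c(=O)c(I)c(-c3ccc(OC)c(OCc4ccccc4)c3)oc2c1 | intermediate
13 | 5-benzyloxy-2-(3-benzyloxy-4-methoxyphenyl)-7-methoxy-3-(4,4,5,5-tetramethyl-1,3,2-dioxaborolan-2-yl)chromen-4-one | COc1cc(OCc2ccccc2)c2c(=O)c(B3OC(C)(C)C(C)(C)O3)c(-c3ccc(OC)c(OCc4ccccc4)c3)oc2c1 | intermediate
14 | 5-benzyloxy-2-(3-benzyloxy-4-methoxyphenyl)-3-hydroxy-7-methoxychromen-4-one | COc1cc(OCc2ccccc2)c2c(=O)c(O)c(-c3ccc(OC)c(OCc4ccccc4)c3)oc2c1 | intermediate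
15 | triethylammonium 5-benzyloxy-2-(3-benzyloxy-4-methoxyphenyl)-7-methoxy-4-oxochromen-3-yl sulfate | COc1cc(OCc2ccccc2)c2c(=O)c(OS(=O)(=O)[O-])c(-c3ccc(OC)c(OCc4ccccc4)c3)oc2c1.CC[NH+](CC)CC | intermediate
16 | triethylammonium 5-hydroxy-2-(3-hydroxy-4-methoxyphenyl)-7-methoxy-4-oxochromen-3-yl sulfate | COc1cc(O)c2c(=O)c(OS(=O)(=O)[O-])c(-c3ccc(OC)c(O)c3)oc2c1.CC[NH+](CC)CC | intermediate
17 | ombuin 3-O-sulfate (achiral) | COc1cc(O)c2c(=O)c(OS(=O)(=O)O)c(-c3ccc(OC)c(O)c3)oc2c1 | target

**Step count**
Total step count: 12. Longest linear sequence: 10 (steps 1, 2, 5–12, or equally steps 3, 4, 5–12).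

**Steps most likely to fail**

Step 7. Electrophilic iodination of the very electron-rich ring A may compete with activation of the alkyne. Transfer of the departing benzyl group to an aromatic carbon, or partial 5-exo closure, may also erode the yield.
The fallback sets out from 9 and separates ring closure from iodination.
- One ortho benzyl ether is removed under chelation control by the ketone (BCl3, 1 equiv, CH2Cl2, −78 °C) to give 1-(2-benzyloxy-6-hydroxy-4-methoxyphenyl)-3-(3-benzyloxy-4-methoxyphenyl)prop-2-yn-1-one F1.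
- DMAP-catalysed 6-endo oxa-Michael cyclisation (DMF, rt to 50 °C) gives 5-benzyloxy-2-(3-benzyloxy-4-methoxyphenyl)-7-methoxychromen-4-one F2.
- Carbonyl-directed deprotonation at C3 (LDA, THF, −78 °C) gives the 3-lithioflavone F3.
- Quenching with I2 brings the route back at 12.

Step 8. Oxidative addition should be easy, but transmetalation at a C3–Pd centre flanked by the 2-aryl group and the carbonyl may be slow, so protodeiodination could take over. Protodeboronation of the product during handling is a further loss channel.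
The fallback sets out from 12 and replaces palladium catalysis by halogen–metal exchange.
- iPrMgCl·LiCl (THF, −78 °C) gives the 3-(chloromagnesio)flavone F4.
- B(OMe)3 traps it as dimethyl [5-benzyloxy-2-(3-benzyloxy-4-methoxyphenyl)-7-methoxy-4-oxochromen-3-yl]boronate F5.
- H2O2/AcOH in the same flask oxidises it, and the route is rejoined at 14 without passing through 13. The metalation–borate–peroxide sequence at C3 of flavones is a known reaction type.

Step 10. Sulfation of a chelated enolic hydroxyl that is flanked on both sides may stall, and the ionic product may lose its sulfate during chromatography.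
The fallback sets out from 14 and uses a protected, neutral sulfate diester.
- 2,2,2-Trichloroethyl chlorosulfate (Et3N, DMAP, THF, 0 °C → rt) gives 5-benzyloxy-2-(3-benzyloxy-4-methoxyphenyl)-7-methoxy-4-oxochromen-3-yl 2,2,2-trichloroethyl sulfate F6, which can be purified on silica like any neutral compound.
- Pd/C with ammonium formate (MeOH, rt) removes the trichloroethyl group reductively and both benzyl ethers by transfer hydrogenolysis, giving ammonium 5-hydroxy-2-(3-hydroxy-4-methoxyphenyl)-7-methoxy-4-oxochromen-3-yl sulfate F7.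
- The cold H+ resin treatment brings the route back at 17.

**Further compounds**
F1 | step 7 | 1-(2-benzyloxy-6-hydroxy-4-methoxyphenyl)-3-(3-benzyloxy-4-methoxyphenyl)prop-2-yn-1-one | COc1cc(O)c(C(=O)C#Cc2ccc(OC)c(OCc3ccccc3)c2)c(OCc2ccccc2)c1
F2 | step 7 | 5-benzyloxy-2-(3-benzyloxy-4-methoxyphenyl)-7-methoxychromen-4-one | COc1cc(OCc2ccccc2)c2c(=O)cc(-c3ccc(OC)c(OCc4ccccc4)c3)oc2c1
F3 | step 7 | 5-benzyloxy-2-(3-benzyloxy-4-methoxyphenyl)-3-lithio-7-methoxychromen-4-one | COc1cc(OCc2ccccc2)c2c(=O)c([Li])c(-c3ccc(OC)c(OCc4ccccc4)c3)oc2c1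
F4 | step 8 | 5-benzyloxy-2-(3-benzyloxy-4-methoxyphenyl)-3-(chloromagnesio)-7-methoxychromen-4-one | COc1cc(OCc2ccccc2)c2c(=O)c([Mg]Cl)c(-c3ccc(OC)c(OCc4ccccc4)c3)oc2c1
F5 | step 8 | dimethyl [5-benzyloxy-2-(3-benzyloxy-4-methoxyphenyl)-7-methoxy-4-oxochromen-3-yl]boronate | COc1cc(OCc2ccccc2)c2c(=O)c(B(OC)OC)c(-c3ccc(OC)c(OCc4ccccc4)c3)oc2c1
F6 | step 10 | 5-benzyloxy-2-(3-benzyloxy-4-methoxyphenyl)-7-methoxy-4-oxochromen-3-yl 2,2,2-trichloroethyl sulfate | COc1cc(OCc2ccccc2)c2c(=O)c(OS(=O)(=O)OCC(Cl)(Cl)Cl)c(-c3ccc(OC)c(OCc4ccccc4)c3)oc2c1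
F7 | step 10 | ammonium 5-hydroxy-2-(3-hydroxy-4-methoxyphenyl)-7-methoxy-4-oxochromen-3-yl sulfate | COc1cc(O)c2c(=O)c(OS(=O)(=O)[O-])c(-c3ccc(OC)c(O)c3)oc2c1.[NH4+]
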